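Cuts, in retrosynthetic order: the C1–C10 epoxide oxygen; the C8–O ester bond (made with inversion); the lactone bonds O–C6 and C11–C12 together, which removes one CO2; ring bond C6–C7; C7=C11 and C8–O; C8–C9 together with the C1=C10 alkene; C1–C10.
Enabling feature: in the five-membered lactone ring, O–C12(=O) lies between C6 and C11. C6 is allylic to the C4=C5 alkene of the ten-membered ring, so it can act as an η3-allyl electrophile. C11 is vinylic (C11=C13) and 1,3 to C6, so it can act as an alkenyl-metal nucleophile, with CO2 as the bridge.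
Forward: the chain comes from nerol (C1–C6, C15), 2-bromoallyl alcohol (C9, C10, C14), triethyl orthoacetate (C7, C8) and a bromo-ylide (C11, C13). The ten-membered ring closes by chromium-mediated 2-bromoallylation (C6–C7), the lactone ring by the CO2 event, then the ester, and the epoxide ring last.
Stereochemistry: 4Z comes from nerol and the ring-trans C1=C10 from the Johnson–Claisen chair. C8 is set by D-proline aminoxylation as an 8α helper that relays to C7 and C6 in the ring closure (Felkin–Anh, anti). C6 is kept by double inversion in the key step, C8 is inverted to 8β in the Mitsunobu esterification, and C1/C10 come from Sharpless epoxidation.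

Key step: step 17

Remark: germacrane numbering is used (ring C1–C10; C11, C12, C13 = lactone side-chain carbons; C14 = CH2OH carbon on C10; C15 = methyl on C4), and α/β refer to the usual drawing with H7 α. PMB = 4-methoxybenzyl, TBS = tert-butyldimethylsilyl, TBDPS = tert-butyldiphenylsilyl, pin = pinacolato, IPr = 1,3-bis(2,6-diisopropylphenyl)imidazol-2-ylidene.

Step 1
Reactants: 1 nerol
Product: 2 neryl 4-methoxybenzyl ether
Conditions: NaH, PMBCl, Bu4NI (cat.), THF, 0 °C → rt
Reagents that add atoms: 4-methoxybenzyl chloride, COc1ccc(CCl)cc1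
Why: Williamson etherification masks the C6 oxygen with a group that can later be removed oxidatively beside an allylic bromide, and nerol supplies the 4Z alkene and C15.

Step 2
Reactants: 2 neryl 4-methoxybenzyl ether
Product: 4 (4Z)-6-(4-methoxybenzyloxy)-4-methylhex-4-enal, via terminal epoxide 3 (not isolated)
Conditions: mCPBA (1.0 equiv), CH2Cl2, 0 °C; then H5IO6, THF–Et2O, 0 °C
Reagents that add atoms: mCPBA, O=C(OO)c1cccc(Cl)c1
Why: Prilezhaev epoxidation prefers the remote, more electron-rich trisubstituted alkene over the one deactivated by the allylic ether oxygen, and periodic acid cleaves the epoxide to the C1 aldehyde with loss of acetone.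

Step 3
Reactants: 5 2-bromoprop-2-en-1-ol
Product: 6 2-bromoallyl TBDPS ether
Conditions: TBDPSCl, imidazole, CH2Cl2, rt
Reagents that add atoms: tert-butyldiphenylsilyl chloride, CC(C)(C)[Si](Cl)(c1ccccc1)c1ccccc1
Why: Standard silylation gives an acid-robust ether on the future C14 oxygen that should outlast the TBS group removed in step 18.

Step 4
Reactants: 6 2-bromoallyl TBDPS ether; 4 (4Z)-6-(4-methoxybenzyloxy)-4-methylhex-4-enal
Product: 8 (6Z)-1-(TBDPS-oxy)-8-(PMB-oxy)-6-methyl-2-methylideneoct-6-en-3-ol (racemic carbinol), via 2-lithioallyl ether 7 (not isolated)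
Conditions: 6, tBuLi (2.0 equiv), Et2O, −78 °C; then 4, −78 °C; then H2O
Reagents that add atoms: none
Why: Bromine–lithium exchange and 1,2-addition of the alkenyllithium to the aldehyde join C1 to C10; the new carbinol centre may be racemic because step 5 erases it.

Step 5
Reactants: 8 (6Z)-1-(TBDPS-oxy)-8-(PMB-oxy)-6-methyl-2-methylideneoct-6-en-3-ol
Product: 9 ethyl (4Z,8Z)-4-[(TBDPS-oxy)methyl]-10-(PMB-oxy)-8-methyldeca-4,8-dienoate
Conditions: MeC(OEt)3 (10 equiv), EtCO2H (cat.), 140 °C
Reagents that add atoms: triethyl orthoacetate, CC(OCC)(OCC)OCC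
Why: Johnson–Claisen rearrangement through a chair with the C2 chain equatorial forms C9–C8 and places C9 trans to C2 (C14 cis to C2) on the new C1=C10 alkene, which is the ring-trans geometry required.

Step 6
Reactants: 9 ethyl (4Z,8Z)-4-[(TBDPS-oxy)methyl]-10-(PMB-oxy)-8-methyldeca-4,8-dienoate
Product: 10 (4Z,8Z)-4-[(TBDPS-oxy)methyl]-10-(PMB-oxy)-8-methyldeca-4,8-dienal
Conditions: iBu2AlH (DIBAL-H, 1.05 equiv), toluene, −78 °C; aq. KNaC4H4O6 work-up
Reagents that add atoms: none
Why: Partial ester reduction stops at the aluminium hemiacetal at low temperature and releases the C7 aldehyde on work-up.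

Step 7
Reactants: 10 (4Z,8Z)-4-[(TBDPS-oxy)methyl]-10-(PMB-oxy)-8-methyldeca-4,8-dienal
Product: 12 ethyl (2Z,4S,6Z,10Z)-4-(anilinooxy)-2-bromo-6-[(TBDPS-oxy)methyl]-12-(PMB-oxy)-10-methyldodeca-2,6,10-trienoate, via aminoxy aldehyde 11 (not isolated)
Conditions: D-proline (20 mol %), PhNO, DMSO, rt; then Ph3P=C(Br)CO2Et, CH2Cl2, 0 °C → rt
Reagents that add atoms: nitrosobenzene, O=Nc1ccccc1; ethyl bromo(triphenylphosphoranylidene)acetate, CCOC(=O)C(Br)=P(c1ccccc1)(c1ccccc1)c1ccccc1
Why: Proline-catalysed α-aminoxylation through the D-proline enamine sets (S)-C8 by catalyst control, and immediate Wittig olefination with the stabilised bromo-ylide traps the labile aldehyde as the Z-bromoenoate (Br cis to C8), adding C11 and C13.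

Step 8
Reactants: 12 ethyl (2Z,4S,6Z,10Z)-4-(anilinooxy)-2-bromo-6-[(TBDPS-oxy)methyl]-12-(PMB-oxy)-10-methyldodeca-2,6,10-trienoate
Product: 13 the corresponding (4S)-4-hydroxy-2-bromotrienoate
Conditions: CuSO4·5H2O (30 mol %), MeOH, 0 °C → rt
Reagents that add atoms: none
Why: Copper-catalysed N–O cleavage frees the C8 hydroxyl without a reducing metal, which would attack the bromoenoate; the ester stays trans to C8 and so cannot lactonise.

Step 9
Reactants: 13 (4S)-4-hydroxy-2-bromotrienoate
Product: 14 the (4S)-4-(TBS-oxy)-2-bromotrienoate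
Conditions: TBSCl, imidazole, DMF, rt
Reagents that add atoms: tert-butyldimethylsilyl chloride, CC(C)(C)[Si](C)(C)Cl
Why: Silylation gives a poor leaving group at C8, so no 1,4-elimination is expected from the later allylchromium, and it provides the polar group for Felkin–Anh control in step 14.

Step 10
Reactants: 14 (4S)-4-(TBS-oxy)-2-bromotrienoate
Product: 15 (2Z,4S,6Z,10Z)-2-bromo-4-(TBS-oxy)-6-[(TBDPS-oxy)methyl]-12-(PMB-oxy)-10-methyldodeca-2,6,10-trien-1-ol
Conditions: iBu2AlH (2.2 equiv), CH2Cl2, −78 °C; aq. KNaC4H4O6 work-up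
Reagents that add atoms: none
Why: 1,2-Reduction of the enoate by DIBAL-H gives the 2-bromoallylic alcohol (C13–OH) and leaves the alkenyl bromide and both silyl ethers untouched.

Step 11
Reactants: 15 (2Z,4S,6Z,10Z)-2-bromo-4-(TBS-oxy)-6-[(TBDPS-oxy)methyl]-12-(PMB-oxy)-10-methyldodeca-2,6,10-trien-1-ol
Product: 16 the corresponding C13 allylic bromide (1,2-dibromide, 2Z,4S,6Z,10Z)
Conditions: CBr4, PPh3, CH2Cl2, 0 °C
Reagents that add atoms: carbon tetrabromide, BrC(Br)(Br)Br
Why: The Appel reaction converts the primary allylic alcohol to the bromide under neutral conditions without allylic transposition.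

Step 12
Reactants: 16 C13 allylic bromide with C6–OPMB
Product: 17 (2Z,6Z,9S,10Z)-11,12-dibromo-9-(TBS-oxy)-7-[(TBDPS-oxy)methyl]-3-methyldodeca-2,6,10-trien-1-ol
Conditions: DDQ, CH2Cl2–pH 7 buffer, 0 °C
Reagents that add atoms: none
Why: Oxidative PMB cleavage by hydride abstraction at the electron-rich benzylic position spares the allylic bromide and the silyl ethers.

Step 13
Reactants: 17 (2Z,6Z,9S,10Z)-11,12-dibromo-9-(TBS-oxy)-7-[(TBDPS-oxy)methyl]-3-methyldodeca-2,6,10-trien-1-ol
Product: 18 the corresponding (2Z)-enal (C6 aldehyde)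
Conditions: MnO2 (20 equiv), CH2Cl2, rt
Reagents that add atoms: none
Why: Neutral heterogeneous allylic oxidation with MnO2 gives the neral-type enal without acid or base that could isomerise the 4Z alkene.

Step 14
Reactants: 18 (2Z)-enal carrying the C13 allylic bromide
Product: 20 11-bromo-6α-hydroxy-8α-(TBS-oxy)-14-(TBDPS-oxy)-12-norgermacra-1(10),4Z,11(13)-triene (7α-H, C1=C10 ring-trans), via allylchromium dichloride 19 (not isolated)
Conditions: CrCl2 (8 equiv, nickel-free), THF, slow addition of 18 to 2 mM, rt; then H2O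
Reagents that add atoms: none
Why: In this Nozaki–Hiyama 2-haloallylation, divalent chromium inserts only into the allylic C–Br bond; the allylchromium then adds through a Zimmerman–Traxler chair (6,7-anti), anti to the C8–O bond with H8 eclipsing the C11–Br bond (Felkin–Anh sense), so the 8α-silyloxy centre sets 7α-H and 6α-OH.

Step 15
Reactants: 20 11-bromo-6α-hydroxy macrocycle
Product: 21 the 11-(pinacolatoboryl) analogue of 20
Conditions: B2pin2, PdCl2(PPh3)2 (3 mol %), PPh3 (6 mol %), KOPh, toluene, 50 °C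
Reagents that add atoms: bis(pinacolato)diboron, CC1(C)OB(B2OC(C)(C)C(C)(C)O2)OC1(C)C
Why: Miyaura borylation of the 1-alkenyl bromide reverses the polarity at C11 under mild base that the free allylic alcohol, the silyl ethers and the 1,5-diene should tolerate.

Step 16
Reactants: 21 11-(pinacolatoboryl)-6α-hydroxy macrocycle
Product: 22 the 6α-(tert-butoxycarbonyloxy) derivative of 21
Conditions: Boc2O, DMAP (cat.), Et3N, CH2Cl2, 0 °C → rt
Reagents that add atoms: di-tert-butyl dicarbonate, CC(C)(C)OC(=O)OC(=O)OC(C)(C)C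
Why: DMAP-catalysed O-acylation with retention at C6 installs a leaving group that releases a non-nucleophilic alkoxide when ionised by zerovalent palladium.

Step 17
Reactants: 22 11-(pinacolatoboryl)-6α-(tert-butoxycarbonyloxy) macrocycle
Product: 24 8α-(TBS-oxy)-14-(TBDPS-oxy)germacra-1(10),4Z,11(13)-trien-12,6α-olide, via copper carboxylate 23 (not isolated)
Conditions: CO2 (1 atm), (IPr)CuCl (10 mol %), NaOtBu (10 mol %), Pd(PPh3)4 (5 mol %), THF (2 mM), 45 °C
Reagents that add atoms: carbon dioxide, O=C=O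
Why: Proposed new method: (IPr)CuOtBu takes the C11 alkenyl group from boron, the alkenylcopper inserts CO2 (C11–C12 bond) to give carboxylate 23, Pd(PPh3)4 ionises the C6 tert-butyl carbonate of 23 with inversion to an η3-allyl complex over C4–C5–C6, the carboxylate attacks C6 on the face away from palladium (O–C6 bond), and the CO2 and tert-butoxide released by the ionisation regenerate (IPr)CuOtBu. The closest known reaction types are the copper-carbene-catalysed carboxylation of alkenylboronic esters with CO2, the copper-catalysed three-component coupling of an organocopper, CO2 and an allylic halide to an allylic ester, and the closure of allylpalladium carboxylates to lactones as in diene–CO2 telomerisation; the new element is their merger into one event on one substrate without stoichiometric base. The γ-lactone ring closes in the 5-exo mode at the secondary allyl terminus C6, whereas attack at the fully substituted C4 would need a seven-membered endo closure. C6 is the only stereocentre formed: two inversions add up to retention of the 6α-oxygen set in step 14, and only this course lets the carboxylate on the β-oriented C11 reach C6 anti to palladium, which gives the trans ring fusion. The step needs CO2 capture to outrun carbon–carbon coupling of the alkenylcopper with the allylpalladium, which should hold because the intramolecular coupling would have to form a methylenecyclopropane or a bridged cyclopentene with a quaternary C4, the bimolecular coupling is slowed by the 2 mM dilution against roughly 0.2 M dissolved CO2, and alkoxide appears only as fast as the carbonate is ionised. The 4Z geometry should hold because syn–anti exchange would require palladium σ-bound at the tertiary C4.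

Step 18
Reactants: 24 8α-(TBS-oxy)-14-(TBDPS-oxy) lactone
Product: 25 8α-hydroxy-14-(TBDPS-oxy)germacra-1(10),4Z,11(13)-trien-12,6α-olide
Conditions: HF·pyridine, pyridine–THF, 0 °C → rt
Reagents that add atoms: none
Why: Under buffered acidic fluoride the TBS ether is cleaved much faster than the TBDPS ether, and the conditions are too mild for transannular cyclisation of the diene.

Step 19
Reactants: 25 8α-hydroxy-14-(TBDPS-oxy) lactone
Product: 26 8β-isobutyryloxy-14-(TBDPS-oxy)germacra-1(10),4Z,11(13)-trien-12,6α-olide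
Conditions: PPh3 and DIAD premixed, THF, 0 °C; then 25 and iPrCO2H, 0 °C → rt
Reagents that add atoms: isobutyric acid, CC(C)C(=O)O
Why: In the Mitsunobu esterification, isobutyrate displaces the 8α-oxyphosphonium group in an SN2 step, which installs the ester and inverts the helper configuration to the required 8β (R) centre in one operation.

Step 20
Reactants: 26 8β-isobutyryloxy-14-(TBDPS-oxy) lactone
Product: 27 14-hydroxy-8β-isobutyryloxygermacra-1(10),4Z,11(13)-trien-12,6α-olide
Conditions: Bu4NF, AcOH (1:1), THF, 0 °C → rt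
Reagents that add atoms: none
Why: Acetic-acid-buffered fluoride desilylation frees the C14 allylic alcohol without basic alkoxide that could open the lactone, add to the methylene lactone or shift the ester.

Step 21
Reactants: 27 14-hydroxy-8β-isobutyryloxygermacra-1(10),4Z,11(13)-trien-12,6α-olide
Product: 28 target, (1R,10S)-1,10-epoxy-14-hydroxy-8β-isobutyryloxygermacra-4Z,11(13)-dien-12,6α-olide
Conditions: Ti(OiPr)4 (20 mol %), L-(+)-diethyl tartrate (24 mol %), tBuOOH, 4 Å molecular sieves, CH2Cl2, −20 °C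
Reagents that add atoms: tert-butyl hydroperoxide, CC(C)(C)OO
Why: Sharpless asymmetric epoxidation is directed by the C14 hydroxyl to C1=C10 only; the L-(+)-tartrate catalyst delivers oxygen to the face that gives (10S,1R), which should coincide with the exposed outer face of the ring-trans alkene, while C4=C5 and the electron-poor C11=C13 remain.

Compound list
1 | nerol | CC(C)=CCC/C(C)=C\CO | starting material
2 | neryl 4-methoxybenzyl ether | COc1ccc(COC/C=C(/C)CCC=C(C)C)cc1 | intermediate
3 | terminal epoxide of 2 (racemic, not isolated) | COc1ccc(COC/C=C(/C)CCC2OC2(C)C)cc1 | intermediate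
4 | (4Z)-6-(4-methoxybenzyloxy)-4-methylhex-4-enal | COc1ccc(COC/C=C(/C)CCC=O)cc1 | intermediate
5 | 2-bromoprop-2-en-1-ol | C=C(Br)CO | starting material
6 | 2-bromoallyl TBDPS ether | C=C(Br)CO[Si](c1ccccc1)(c1ccccc1)C(C)(C)C | intermediate
7 | 2-lithioallyl TBDPS ether (not isolated) | [Li]C(=C)CO[Si](c1ccccc1)(c1ccccc1)C(C)(C)C | intermediate
8 | (6Z)-1-(TBDPS-oxy)-8-(PMB-oxy)-6-methyl-2-methylideneoct-6-en-3-ol (racemic) | COc1ccc(COC/C=C(/C)CCC(O)C(=C)CO[Si](c2ccccc2)(c2ccccc2)C(C)(C)C)cc1 | intermediate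
9 | ethyl (4Z,8Z)-4-[(TBDPS-oxy)methyl]-10-(PMB-oxy)-8-methyldeca-4,8-dienoate | COc1ccc(COC/C=C(/C)CC/C=C(\CO[Si](c2ccccc2)(c2ccccc2)C(C)(C)C)CCC(=O)OCC)cc1 | intermediate
10 | (4Z,8Z)-4-[(TBDPS-oxy)methyl]-10-(PMB-oxy)-8-methyldeca-4,8-dienal | COc1ccc(COC/C=C(/C)CC/C=C(\CO[Si](c2ccccc2)(c2ccccc2)C(C)(C)C)CCC=O)cc1 | intermediate
11 | (2S)-2-(anilinooxy) derivative of 10 (not isolated) | COc1ccc(COC/C=C(/C)CC/C=C(\CO[Si](c2ccccc2)(c2ccccc2)C(C)(C)C)C[C@H](ONc2ccccc2)C=O)cc1 | intermediate
12 | ethyl (2Z,4S,6Z,10Z)-4-(anilinooxy)-2-bromo-6-[(TBDPS-oxy)methyl]-12-(PMB-oxy)-10-methyldodeca-2,6,10-trienoate | COc1ccc(COC/C=C(/C)CC/C=C(\CO[Si](c2ccccc2)(c2ccccc2)C(C)(C)C)C[C@H](ONc2ccccc2)/C=C(\Br)C(=O)OCC)cc1 | intermediate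
13 | (4S)-4-hydroxy analogue of 12 | COc1ccc(COC/C=C(/C)CC/C=C(\CO[Si](c2ccccc2)(c2ccccc2)C(C)(C)C)C[C@H](O)/C=C(\Br)C(=O)OCC)cc1 | intermediate
14 | (4S)-4-(TBS-oxy) analogue of 12 | COc1ccc(COC/C=C(/C)CC/C=C(\CO[Si](c2ccccc2)(c2ccccc2)C(C)(C)C)C[C@H](O[Si](C)(C)C(C)(C)C)/C=C(\Br)C(=O)OCC)cc1 | intermediate
15 | (2Z,4S,6Z,10Z)-2-bromo-4-(TBS-oxy)-6-[(TBDPS-oxy)methyl]-12-(PMB-oxy)-10-methyldodeca-2,6,10-trien-1-ol | COc1ccc(COC/C=C(/C)CC/C=C(\CO[Si](c2ccccc2)(c2ccccc2)C(C)(C)C)C[C@H](O[Si](C)(C)C(C)(C)C)/C=C(\Br)CO)cc1 | intermediate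
16 | C13 allylic bromide derived from 15 | COc1ccc(COC/C=C(/C)CC/C=C(\CO[Si](c2ccccc2)(c2ccccc2)C(C)(C)C)C[C@H](O[Si](C)(C)C(C)(C)C)/C=C(\Br)CBr)cc1 | intermediate
17 | (2Z,6Z,9S,10Z)-11,12-dibromo-9-(TBS-oxy)-7-[(TBDPS-oxy)methyl]-3-methyldodeca-2,6,10-trien-1-ol | OC/C=C(/C)CC/C=C(\CO[Si](c1ccccc1)(c1ccccc1)C(C)(C)C)C[C@H](O[Si](C)(C)C(C)(C)C)/C=C(\Br)CBr | intermediate
18 | (2Z)-enal derived from 17 | O=C/C=C(/C)CC/C=C(\CO[Si](c1ccccc1)(c1ccccc1)C(C)(C)C)C[C@H](O[Si](C)(C)C(C)(C)C)/C=C(\Br)CBr | intermediate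
19 | allylchromium dichloride derived from 18 (not isolated) | O=C/C=C(/C)CC/C=C(\CO[Si](c1ccccc1)(c1ccccc1)C(C)(C)C)C[C@H](O[Si](C)(C)C(C)(C)C)/C=C(\Br)C[Cr](Cl)Cl | intermediate
20 | 11-bromo-6α-hydroxy-8α-(TBS-oxy)-14-(TBDPS-oxy)-12-norgermacra-1(10),4Z,11(13)-triene | C=C(Br)[C@H]1[C@H](O)/C=C(/C)CC/C=C(\CO[Si](c2ccccc2)(c2ccccc2)C(C)(C)C)C[C@@H]1O[Si](C)(C)C(C)(C)C | intermediate
21 | 11-(pinacolatoboryl) analogue of 20 | C=C(B2OC(C)(C)C(C)(C)O2)[C@H]1[C@H](O)/C=C(/C)CC/C=C(\CO[Si](c2ccccc2)(c2ccccc2)C(C)(C)C)C[C@@H]1O[Si](C)(C)C(C)(C)C | intermediate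
22 | 6α-(tert-butoxycarbonyloxy) derivative of 21 | C=C(B2OC(C)(C)C(C)(C)O2)[C@H]1[C@H](OC(=O)OC(C)(C)C)/C=C(/C)CC/C=C(\CO[Si](c2ccccc2)(c2ccccc2)C(C)(C)C)C[C@@H]1O[Si](C)(C)C(C)(C)C | intermediate
23 | C11 carboxylate of 22 as its (IPr)Cu salt, carbene ligand omitted from the SMILES (not isolated) | [Cu+].C=C(C(=O)[O-])[C@H]1[C@H](OC(=O)OC(C)(C)C)/C=C(/C)CC/C=C(\CO[Si](c2ccccc2)(c2ccccc2)C(C)(C)C)C[C@@H]1O[Si](C)(C)C(C)(C)C | intermediate
24 | 8α-(TBS-oxy)-14-(TBDPS-oxy)germacra-1(10),4Z,11(13)-trien-12,6α-olide | C=C1C(=O)O[C@@H]2/C=C(/C)CC/C=C(\CO[Si](c3ccccc3)(c3ccccc3)C(C)(C)C)C[C@H](O[Si](C)(C)C(C)(C)C)[C@@H]12 | intermediate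
25 | 8α-hydroxy-14-(TBDPS-oxy)germacra-1(10),4Z,11(13)-trien-12,6α-olide | C=C1C(=O)O[C@@H]2/C=C(/C)CC/C=C(\CO[Si](c3ccccc3)(c3ccccc3)C(C)(C)C)C[C@H](O)[C@@H]12 | intermediate
26 | 8β-isobutyryloxy-14-(TBDPS-oxy)germacra-1(10),4Z,11(13)-trien-12,6α-olide | C=C1C(=O)O[C@@H]2/C=C(/C)CC/C=C(\CO[Si](c3ccccc3)(c3ccccc3)C(C)(C)C)C[C@@H](OC(=O)C(C)C)[C@@H]12 | intermediate
27 | 14-hydroxy-8β-isobutyryloxygermacra-1(10),4Z,11(13)-trien-12,6α-olide | C=C1C(=O)O[C@@H]2/C=C(/C)CC/C=C(\CO)C[C@@H](OC(=O)C(C)C)[C@@H]12 | intermediate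
28 | CNP0247143.1, (1R,10S)-1,10-epoxy-14-hydroxy-8β-isobutyryloxygermacra-4Z,11(13)-dien-12,6α-olide | C=C1C(=O)O[C@@H]2/C=C(/C)CC[C@H]3O[C@]3(CO)C[C@@H](OC(=O)C(C)C)[C@@H]12 | target

Total step count: 21. Longest linear sequence: 20 (steps 1, 2 and 4–21; step 3 is the side branch).

Steps most likely to fail

Step 17. The alkenylcopper may be intercepted by the allylpalladium before it meets CO2, giving carbon–carbon coupling. The boronate may also protodeboronate, the allyl complex may lose a β-hydrogen to give a triene, or the product may be re-ionised. The fallback uses known chemistry and sets out from 20. Palladium-catalysed carbonylative lactonisation (Pd(PPh3)4, CO 1 atm, Et3N, MeCN, 60 °C) turns the alkenyl bromide into an acylpalladium that the 6α-hydroxyl captures with retention. This returns to the route at 24 and makes steps 15 and 16 unnecessary.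

Step 14. Oligomerisation may compete with ten-membered ring closure, the 2-bromoallylchromium may lose bromide by 1,2-elimination to give an allene, and facial selectivity may erode in the medium-ring transition state. The fallback replaces direct closure by contraction of a larger, easier ring and sets out from 17. Intramolecular Williamson etherification (NaH, THF, 5 mM) between the C6 hydroxyl and the C13 allylic bromide should give the thirteen-membered cyclic bis-allylic ether F1. Deprotonation at C6 with LiN(iPr)2 (THF, −78 °C) followed by [2,3]-Wittig ring contraction then makes the same C6–C7 bond, moves the alkene to C11=C13 and frees the C6 alkoxide, returning to the route at 20.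

Step 19. Substitution at the hindered C8 may be slow, so that elimination toward C9 or C7 or phosphine addition to the methylene lactone takes over. The fallback separates activation from displacement and sets out from 25. Sulfonylation (ClCH2SO2Cl, pyridine, 0 °C) should give the 8α-chloromethanesulfonate F2. Displacement with CsO2CCH(CH3)2 and 18-crown-6 in toluene at 60 °C then proceeds with inversion and without phosphine, returning to the route at 26.

Further compounds
F0 | step 17 | none | none
F1 | step 14 | thirteen-membered cyclic bis-allylic ether (O bridging C6 and C13) | O1C/C=C(/C)CC/C=C(\CO[Si](c2ccccc2)(c2ccccc2)C(C)(C)C)C[C@H](O[Si](C)(C)C(C)(C)C)/C=C(\Br)C1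
F2 | step 19 | 8α-chloromethanesulfonate of 25 | C=C1C(=O)O[C@@H]2/C=C(/C)CC/C=C(\CO[Si](c3ccccc3)(c3ccccc3)C(C)(C)C)C[C@H](OS(=O)(=O)CCl)[C@@H]12
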